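Watch two losses.

| flask | Q | D | temperature | remark | time |
|---|---|---|---|---|---|
| ash | 0.14 M | 14 mM | 40 °C | run made earlier |  |
| birch | 0.22 M | 14 mM | 62 °C | run made earlier |  |
| alder | 0.29 M | 28 mM | 40 °C | run made earlier |  |
| Saturday's | 0.29 M | 14 mM | 70 °C |  | 12 min |
| Friday's | 0.29 M | 14 mM | 50 °C |  | 12 min |
| Thursday's | 0.29 M | 14 mM | 30 °C |  | 12 min |

- ash (time / min: L / %, Q / %): 6.00: 37.1, 58.6; 12.0: 59.1, 32.7; 20.0: 73.4, 15.9; 25.0: 80.2, 9.4; 40.0: 87.6, 2.0
- birch (time / min: L / %, Q / %): 0.667: 17.4, 77.0; 2.00: 38.8, 50.8; 3.00: 47.4, 32.8; 5.00: 62.8, 16.0; 8.00: 67.9, 4.3; 10.0: 72.6, 4.0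
- alder (time / min: L / %, Q / %): 8.00: 69.1, 26.3; 20.0: 91.7, 2.8; 25.0: 93.4, 1.4; 40.0: 92.4, 0.4

(standard deviation of a reading: 1 percentage point)

- what was read earlier has a scatter of 1 percentage point, one standard deviation
- a reading or a percentage of L counts all its forms, free or not

- the flask with the highest amount of L, in percent of the Q charged ("all alike" if they lie within 1.5 percentage points) (Saturday's / Friday's / Thursday's / all alike)
- final L, as a percentage of the Q charged, in Saturday's
- final L, as a percentage of the Q charged, in Friday's
- final L, as a percentage of the Q charged, in Thursday's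

What can a charge of Q do here? It can stay unused, become L, or go elsewhere, so two losses stand against L.

How is the second loss measured? By the L share s (the selectivity), which is L made per Q used. The birch run gives 75.7 % at its first reading and 75.6 % at its last, but 78.9 % at its second and 70.5 % at its third, so the match of first and last is no proof that s holds along that run. As a simplification, I take the last reading of a run as its s. The ash run ends at 89.4 % at 40 °C, and the birch run at 75.6 % at 62 °C.

And the alder run? It carries twice the D of the three flasks, so it stays out of this line.

What is s at 50 °C, where no run stands? The odds s/(1-s) are 8.42 and 3.10 in those two runs. A straight line of their logarithm against temperature gives 5.35, so my L share for Friday's is 84.3 %.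

And the first loss? I treat Q as falling first order, with constant k. The ash run gives 0.0919 /min and the birch run 0.367 /min, and the same line gives 0.172 /min for Friday's.

Where does control change hands? Where unused Q meets Q gone elsewhere. In Friday's, by my reckoning, unused Q stands at 12.6 %, a little less than the 13.8 % gone elsewhere. In Thursday's, unused Q at 55.5 % far exceeds the 3.12 % gone elsewhere. In Saturday's, unused Q at 0.0695 % lies far below the 31.6 % gone elsewhere. I therefore commit to 73.6 % of L for Friday's, 41.4 % for Thursday's and 68.3 % for Saturday's.

The weak spot? Two points give a line with no test of it, and Thursday's and Saturday's lie outside its span.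

The forecast names Friday's, with 68 % (63 % to 72 %) for Saturday's, 73 % (70 % to 76 %) for Friday's and 41 % (38.5 % to 43.5 %) for Thursday's. In its words, “L therefore does not decay, and a parallel loss competes”. My Friday's figure lies 0.60 percentage points above the forecast's.

The flasks give 62.9 % in Saturday's, 70.9 % in Friday's and 40.6 % in Thursday's, so Friday's holds the most L, and Saturday's falls 5.1 points below the forecast.

    G ⇌ L, rate k1*(cs1 - [L]) while solid is left; crystals form when [L] > cs1 (solubility = 0.220 M, k = 0.970 /min)
    Q + L → J (k = 0.400 /M/min, Ea = 84.0 kJ/mol)
    Q → Z (k = 0.145 /min, Ea = 94.0 kJ/mol)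
    Q + D → D + L (k = 29.4 /M/min, Ea = 48.0 kJ/mol)
    (constants at 70 °C)

At 12 min, Friday's holds 12.5 % of Q unused and 16.6 % in Z and J together, J counted as two. The share 84.3 % applied to the Q used there gives 73.7 % of L, against the 70.9 % found. The neighbouring flask is Friday's read at 3.0 min, with the charge and temperature held. It still has 60 % of its Q unused, so the same share gives 33.3 % of L, and that flask holds 33.6 %.

The data come from a simulation for substances that don't exist, and the scatter is random.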